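The ten-membered carbocycle (C1–C10) is opened at C5–C6. C6 is the γ-carbon of the butenolide ring (O, C6, C7, C11, C12) and C5 bears oxygen. C5–C6 is therefore the bond that a γ-selective (vinylogous) aldol addition would form. The precursor 27 is an acyclic 2-silyloxyfuran, planar at C6. Its C7 side chain carries C8–OTES, the 1,10-epoxide, the Z-C2=C3 alkene and a quaternary C4 whose PMB ether sits next to the C5 aldehyde. Magnesium chelation of the aldehyde and ether oxygens lets furan C6 attack C5. One operation closes the ring, restores the butenolide and sets C5 and C6. The C5 hydroxyl later leaves when O4 closes the 4,5-epoxide with inversion.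

Key step: step 20

Remarks that apply to the whole route
- Numbering: germacranolide numbering of the target is used for every intermediate. C1–C10 is the ring, C11–C13 the lactone side, C14 sits on C10 and C15 on C4.
- Protecting groups: TES sits on O8 and O13 and both are removed together. TBS sits on O14 and is removed last with buffered HF, so no basic fluoride is needed. PMB sits on O4; it chelates, and it is put in place by the C–O bond-forming step 1.
- Stereochemical check: 28 must be 4R,5R,6S, with O4, O5 and O6 all syn along C3–C7. Inversion at C5 in step 23 then gives 5S of the target and the cis relation of C3 and C6 on the 4,5-epoxide.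
- Assumption: the (R,R)-ligand of step 1 is taken to give (S)-3. If it gives (R)-3, the (S,S)-ligand is used instead.

Step 1
Reactants: 1 2-methyl-2-vinyloxirane (racemic), 2 4-methoxybenzyl alcohol
Product: 3 (S)-2-[(4-methoxybenzyl)oxy]-2-methylbut-3-en-1-ol
Conditions: Pd2(dba)3·CHCl3 (1 mol %), (R,R)-DACH-phenyl Trost ligand (3 mol %), Et3B (1 mol %), CH2Cl2, rt
Reagents that add atoms: none
Why: Palladium-catalysed dynamic kinetic asymmetric allylic etherification: zerovalent palladium ionises both epoxide enantiomers to interconverting π-allyl complexes, the boron-bound alkoxide delivers the alcohol to the tertiary terminus, and the chiral ligand sets C4 while placing PMB on the tertiary oxygen without a separate protection.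

Step 2
Reactants: 3 (S)-2-[(4-methoxybenzyl)oxy]-2-methylbut-3-en-1-ol
Product: 4 (S)-2-[(4-methoxybenzyl)oxy]-2-methylbut-3-enal
Conditions: Dess–Martin periodinane, CH2Cl2, 0 °C to rt
Reagents that add atoms: none
Why: Dess–Martin oxidation of a primary alcohol gives an aldehyde that has no α-hydrogen, so C4 cannot epimerise.

Step 3
Reactants: 4 (S)-2-[(4-methoxybenzyl)oxy]-2-methylbut-3-enal
Product: 5 (S)-3-[(4-methoxybenzyl)oxy]-3-methylpent-1-en-4-yne
Conditions: dimethyl (1-diazo-2-oxopropyl)phosphonate, K2CO3, MeOH, 0 °C to rt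
Reagents that add atoms: dimethyl (1-diazo-2-oxopropyl)phosphonate, COP(=O)(OC)C(=[N+]=[N-])C(C)=O
Why: Ohira–Bestmann homologation converts the non-enolisable aldehyde into the terminal alkyne C2≡C3 under mild carbonate conditions, and the remaining vinyl group serves as the masked C5 aldehyde so that C5 needs no protecting group.

Step 4
Reactants: 6 4-tert-butoxy-4-oxobutanoic acid
Product: 7 tert-butyl 4-[methoxy(methyl)amino]-4-oxobutanoate
Conditions: MeNH(OMe)·HCl, EDC·HCl, Et3N, CH2Cl2, 0 °C to rt
Reagents that add atoms: N,O-dimethylhydroxylamine hydrochloride, CNOC.Cl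
Why: Carbodiimide amide coupling gives the Weinreb amide, which will stop the later aryl-lithium addition at the ketone stage.

Step 5
Reactants: 8 furan-3-ylmethanol
Product: 9 tert-butyl(furan-3-ylmethoxy)dimethylsilane
Conditions: TBSCl, imidazole, DMF, rt
Reagents that add atoms: tert-butyldimethylsilyl chloride, CC(C)(C)[Si](C)(C)Cl
Why: Routine O-silylation of a primary alcohol installs the silyl group that is to migrate in the next step.

Step 6
Reactants: 9 tert-butyl(furan-3-ylmethoxy)dimethylsilane
Product: 11 [2-(tert-butyldimethylsilyl)furan-3-yl]methanol, via 2-lithiofuran 10 (not isolated)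
Conditions: n-BuLi, HMPA, THF, −78 °C to rt; H2O
Reagents that add atoms: none
Why: α-Lithiation next to the side chain followed by 1,4 O→C silyl migration (retro-Brook rearrangement, established for 3-(silyloxymethyl)furans) puts silicon on the carbon that will become the lactone carbonyl C12 and frees O13.

Step 7
Reactants: 11 [2-(tert-butyldimethylsilyl)furan-3-yl]methanol, 7 tert-butyl 4-[methoxy(methyl)amino]-4-oxobutanoate
Product: 13 tert-butyl 4-[5-(tert-butyldimethylsilyl)-4-(hydroxymethyl)furan-3-yl]-4-oxobutanoate, via C,O-dilithio species 12 (not isolated)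
Conditions: n-BuLi (2.2 equiv), LiCl, DME, 0 °C; then 7, −78 to 0 °C; H2O
Reagents that add atoms: none
Why: With one α-position blocked by silicon, the lithium alkoxide directs the second lithiation to the neighbouring ring carbon (future C7), and the Weinreb ketone synthesis forms C7–C8 while the hindered tert-butyl ester stays intact.

Step 8
Reactants: 13 tert-butyl 4-[5-(tert-butyldimethylsilyl)-4-(hydroxymethyl)furan-3-yl]-4-oxobutanoate
Product: 14 tert-butyl (4S)-4-[5-(tert-butyldimethylsilyl)-4-(hydroxymethyl)furan-3-yl]-4-hydroxybutanoate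
Conditions: RuCl[(S,S)-TsDPEN](p-cymene) (1 mol %), HCO2H/Et3N (5:2), CH2Cl2, rt
Reagents that add atoms: none
Why: Noyori–Ikariya asymmetric transfer hydrogenation of an aryl alkyl ketone, in which the (S,S)-catalyst gives the (S)-carbinol as with acetophenone-type substrates and thereby sets C8; it tolerates the free O13–H, and the tert-butyl ester resists lactonisation.

Step 9
Reactants: 14 tert-butyl (4S)-4-[5-(tert-butyldimethylsilyl)-4-(hydroxymethyl)furan-3-yl]-4-hydroxybutanoate
Product: 15 bis-TES ether of 14 (O8 and O13 silylated; 8S)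
Conditions: TESCl (2.5 equiv), imidazole, DMF, 0 °C to rt
Reagents that add atoms: chlorotriethylsilane, CC[Si](Cl)(CC)CC
Why: Routine double O-silylation gives O8 and O13 the same labile group so that both can be released together late in the route.

Step 10
Reactants: 15 bis-TES ether (8S)
Product: 17 α-formyl ester (tert-butyl ester formylated at C10; 8S; C10 epimers and enol form), via lithium enolate 16 (not isolated)
Conditions: LiN(iPr)2 (2.1 equiv), THF, −78 °C; CF3CH2OCHO, −78 to −20 °C; H2O
Reagents that add atoms: 2,2,2-trifluoroethyl formate, O=COCC(F)(F)F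
Why: Crossed Claisen condensation (formylation) of the ester enolate introduces C1, and the configuration at C10 does not matter because this carbon becomes sp2 in the next step.

Step 11
Reactants: 17 α-formyl ester (8S)
Product: 18 (Z)-enol tosylate (TsO–C1H=C10 with OTs cis to the tert-butyl ester C14; 8S)
Conditions: TsCl, N-methylimidazole, LiOH, CH2Cl2, 0 °C
Reagents that add atoms: p-toluenesulfonyl chloride, Cc1ccc(cc1)S(=O)(=O)Cl
Why: Stereoselective enol tosylation of an α-formyl ester, in which lithium chelation between enolate and ester oxygens holds the Z-enolate so that OTs ends cis to C14, which fixes the C1=C10 geometry needed for the trans-fused 1,10-epoxide.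

Step 12
Reactants: 18 (Z)-enol tosylate (8S), 5 (S)-3-[(4-methoxybenzyl)oxy]-3-methylpent-1-en-4-yne
Product: 19 tert-butyl enynoate (C1=C10 Z with C2 cis to C14; C2≡C3; 4S,8S)
Conditions: PdCl2(PPh3)2 (5 mol %), CuI (10 mol %), i-Pr2NEt, MeCN, 50 °C
Reagents that add atoms: none
Why: Sonogashira coupling of an ester-activated enol tosylate proceeds with retention of alkene geometry and forms C1–C2, joining the two fragments.

Step 13
Reactants: 19 tert-butyl enynoate (4S,8S)
Product: 20 (Z)-enynol (C14H2OH cis to C2; 4S,8S)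
Conditions: i-Bu2AlH (3 equiv), CH2Cl2, −78 to −40 °C; aq. potassium sodium tartrate
Reagents that add atoms: none
Why: 1,2-Reduction of the conjugated ester with i-Bu2AlH gives the allylic alcohol without touching the alkyne, the vinyl group, the silyl ethers or the C-silyl furan.

Step 14
Reactants: 20 (Z)-enynol (4S,8S)
Product: 21 alkynyl epoxy alcohol (1R,4S,8S,10S)
Conditions: Ti(OiPr)4 (20 mol %), L-(+)-diethyl tartrate (24 mol %), t-BuOOH, 4 Å molecular sieves, CH2Cl2, −20 °C
Reagents that add atoms: tert-butyl hydroperoxide, CC(C)(C)OO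
Why: Katsuki–Sharpless asymmetric epoxidation under reagent control: L-(+)-tartrate makes the carbinol-bearing alkene carbon S as in the (2S)-epoxy alcohols from simple allylic alcohols, so C10 is S; suprafacial oxygen transfer to the Z-alkene makes C1 R, and the vinyl group and the furan lack a directing hydroxyl and stay untouched.

Step 15
Reactants: 21 alkynyl epoxy alcohol (1R,4S,8S,10S)
Product: 22 O14-TBS ether of 21
Conditions: TBSCl, imidazole, DMF, 0 °C to rt
Reagents that add atoms: tert-butyldimethylsilyl chloride, CC(C)(C)[Si](C)(C)Cl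
Why: Routine silylation of the primary epoxy alcohol under non-basic conditions avoids epoxide migration and installs the group that is removed last.

Step 16
Reactants: 22 O14-TBS ether (1R,4S,8S,10S)
Product: 23 butenolide (C12=O, C6H2, C7=C11; 1R,4S,8S,10S)
Conditions: AcOOH (32 % in AcOH), NaOAc, CH2Cl2, 0 °C
Reagents that add atoms: peracetic acid, CC(=O)OO
Why: Peracid oxidation of a 2-silylfuran, in which attack at the silylated carbon, C→O silyl shift and hydrolysis place the carbonyl regiospecifically at C12, while the alkyne, the hindered monosubstituted vinyl group and the PMB ether react far more slowly.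

Step 17
Reactants: 23 butenolide (1R,4S,8S,10S)
Product: 25 alkynyl aldehyde (C5 aldehyde; 1R,4R,8S,10S), via vicinal diol 24 (not isolated)
Conditions: OsO4 (2 mol %), NaIO4 (4 equiv), 2,6-lutidine, dioxane/H2O (3:1), rt
Reagents that add atoms: osmium tetroxide, O=[Os](=O)(=O)=O; sodium periodate, [Na+].[O-]I(=O)(=O)=O
Why: Lemieux–Johnson cleavage attacks the only reactive alkene, the terminal vinyl group, because the butenolide alkene is tetrasubstituted and electron-poor and the alkyne is inert, and it releases the non-enolisable C5 aldehyde under buffered conditions.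

Step 18
Reactants: 25 alkynyl aldehyde (1R,4R,8S,10S)
Product: 26 butenolide aldehyde with Z-C2=C3 alkene (1R,2Z,4R,8S,10S)
Conditions: H2 (1 atm), Pd/CaCO3 poisoned with Pb(OAc)2 (Lindlar catalyst), quinoline, EtOAc, rt
Reagents that add atoms: none
Why: Lindlar semihydrogenation adds hydrogen syn to the alkyne and gives the Z-alkene, and the poisoned catalyst leaves the aldehyde, the PMB ether, the epoxide and the tetrasubstituted butenolide alkene alone.

Step 19
Reactants: 26 butenolide aldehyde (1R,2Z,4R,8S,10S)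
Product: 27 2-(tert-butyldimethylsilyloxy)furan aldehyde (1R,2Z,4R,8S,10S)
Conditions: TBSOTf (1.2 equiv), Et3N (3 equiv), CH2Cl2, −78 to −20 °C; cold aq. NaHCO3, pentane; used directly
Reagents that add atoms: tert-butyldimethylsilyl trifluoromethanesulfonate, CC(C)(C)[Si](C)(C)OS(=O)(=O)C(F)(F)F
Why: Soft enolisation and O-silylation of a butenolide with a silyl triflate and an amine removes a C6 proton to give the aromatic 2-silyloxyfuran; the aldehyde cannot enolise, and excess amine at low temperature keeps the triflate from activating the aldehyde or the epoxide.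

Step 20
Reactants: 27 2-(tert-butyldimethylsilyloxy)furan aldehyde (1R,2Z,4R,8S,10S)
Product: 28 ten-membered C5 alcohol with restored butenolide (1R,2Z,4R,5R,6S,8S,10S)
Conditions: MgBr2·OEt2 (4 equiv), 2,6-di-tert-butyl-4-methylpyridine (0.5 equiv), CH2Cl2, −40 °C, 27 added by syringe pump over 10 h (final 1 mM); pH 7 buffer
Reagents that add atoms: none
Why: Proposed new method: MgBr2 ties the C5 aldehyde oxygen and the C4 PMB-ether oxygen into a five-membered chelate, the electron-rich furan attacks the activated carbonyl through its free 5-position (C6), and transfer of the silyl group to bromide restores the butenolide. The closest known reactions are intermolecular chelation-controlled vinylogous Mukaiyama aldol additions of 2-silyloxyfurans to α-alkoxy aldehydes and intramolecular versions that close five- to seven-membered rings; a ten-membered closure has not been shown. The ring closes in a 10-(enolendo)-exo-trig mode, with C6=C7 of the furan inside the new ring and the C=O bond outside it. C5 is controlled by the chelate, in which the C3 arm and the C15 methyl lie on opposite faces, so that attack on the methyl face (C3–C4–C5–C6 antiperiplanar, a low-strain arrangement in a ten-membered ring) gives 5R, syn to O4; C6 is controlled by the furan face that the tether (8S centre, trans-1,10-epoxide, Z-alkene) can present, and the required 5,6-syn (6S) result is also the usual preference of Lewis-acid-promoted silyloxyfuran additions. The step needs γ- over α-attack (C11 already bears CH2OTES and would become quaternary), ring closure over oligomerisation (slow addition, 1 mM) and survival of the vinyl epoxide and silyl ethers (−40 °C, hindered pyridine to trap HBr, chelation of the aldehyde outcompeting epoxide binding). Both centres must come out right here, because later base treatment would cause retro-aldol cleavage or β-elimination at C5 and not clean epimerisation at C6.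

Step 21
Reactants: 28 ten-membered C5 alcohol (1R,2Z,4R,5R,6S,8S,10S)
Product: 29 C5 mesylate of 28
Conditions: MsCl (1.5 equiv), Et3N (2 equiv), CH2Cl2, −40 °C, 20 min; cold pH 7 buffer
Reagents that add atoms: methanesulfonyl chloride, CS(=O)(=O)Cl
Why: Mesylation of the only free hydroxyl with retention at C5, run cold and short so that the amine cannot start β-elimination through the acidic C6–H; blocking O5 at this point also prevents acetal formation in the next step.

Step 22
Reactants: 29 C5 mesylate (1R,2Z,4R,5R,6S,8S,10S)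
Product: 30 C4 hydroxy C5 mesylate (1R,2Z,4R,5R,6S,8S,10S)
Conditions: DDQ (1.5 equiv), CH2Cl2/pH 7 phosphate buffer (10:1), 0 °C
Reagents that add atoms: none
Why: Oxidative PMB cleavage with DDQ (benzylic hydride abstraction, then hydrolysis of the hemiacetal) is neutral and spares the epoxide, the silyl ethers, the mesylate and the butenolide.

Step 23
Reactants: 30 C4 hydroxy C5 mesylate (1R,2Z,4R,5R,6S,8S,10S)
Product: 32 bis-epoxide (1R,2Z,4R,5S,6S,8S,10S), via potassium alkoxide 31 (not isolated)
Conditions: KN(SiMe3)2 (0.98 equiv), THF (2 mM), −78 to −20 °C; pH 7 buffer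
Reagents that add atoms: none
Why: Intramolecular Williamson-type 3-exo-tet closure in which O4 displaces the mesylate with inversion (5R to 5S, C3 and C6 cis on the oxirane); slightly less than one equivalent of strong base deprotonates O–H much faster than C6–H, and the gem-disubstituted alkoxide should close before proton transfer can start elimination.

Step 24
Reactants: 32 bis-epoxide (1R,2Z,4R,5S,6S,8S,10S)
Product: 33 8,13-diol with O14-TBS retained
Conditions: HF·pyridine, excess pyridine, THF, 0 °C
Reagents that add atoms: none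
Why: Selective fluoride-mediated desilylation removes both TES ethers well before the primary TBS ether on the hindered C14, and the pyridine buffer avoids both strong acid (vinyl epoxides) and base (C6–H).

Step 25
Reactants: 33 8,13-diol
Product: 34 13-acetate with free O8–H
Conditions: AcCl (1.05 equiv), 2,4,6-collidine, CH2Cl2, −78 °C
Reagents that add atoms: acetyl chloride, CC(=O)Cl
Why: Chemoselective acylation of a primary over a hindered secondary alcohol with acetyl chloride and collidine at low temperature, using a base too weak to deprotonate C6.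

Step 26
Reactants: 34 13-acetate with free O8–H, 35 (R)-2-methylbutanoic acid
Product: 36 8-O-[(R)-2-methylbutanoyl] 13-acetate with O14-TBS
Conditions: DCC, DMAP (0.2 equiv), CH2Cl2, 0 °C to rt
Reagents that add atoms: none
Why: Steglich esterification acylates O8 with retention at C8 and carries the acid stereocentre in from 35, with little DMAP and low temperature to limit α-epimerisation of the acyl donor and deprotonation at C6.

Step 27
Reactants: 36 8-O-[(R)-2-methylbutanoyl] 13-acetate with O14-TBS
Product: 37 target CNP0108300.1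
Conditions: HF·pyridine, pyridine, THF, 0 °C to rt
Reagents that add atoms: none
Why: Buffered fluoride desilylation frees O14–H without basic fluoride, so the esters, both vinyl epoxides and the base-sensitive C6–H/C13–OAc array are not put at risk.

Compound list
1 | 2-methyl-2-vinyloxirane (racemic) | CC1(C=C)CO1 | starting material
2 | 4-methoxybenzyl alcohol | COc1ccc(CO)cc1 | starting material
3 | (S)-2-[(4-methoxybenzyl)oxy]-2-methylbut-3-en-1-ol | OC[C@@](C)(OCc1ccc(OC)cc1)C=C | intermediate
4 | (S)-2-[(4-methoxybenzyl)oxy]-2-methylbut-3-enal | O=C[C@@](C)(OCc1ccc(OC)cc1)C=C | intermediate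
5 | (S)-3-[(4-methoxybenzyl)oxy]-3-methylpent-1-en-4-yne | C#C[C@@](C)(OCc1ccc(OC)cc1)C=C | intermediate
6 | 4-tert-butoxy-4-oxobutanoic acid | CC(C)(C)OC(=O)CCC(=O)O | starting material
7 | tert-butyl 4-[methoxy(methyl)amino]-4-oxobutanoate | CON(C)C(=O)CCC(=O)OC(C)(C)C | intermediate
8 | furan-3-ylmethanol | OCc1ccoc1 | starting material
9 | tert-butyl(furan-3-ylmethoxy)dimethylsilane | CC(C)(C)[Si](C)(C)OCc1ccoc1 | intermediate
10 | 2-lithio derivative of 9 | [Li]c1occc1CO[Si](C)(C)C(C)(C)C | intermediate
11 | [2-(tert-butyldimethylsilyl)furan-3-yl]methanol | OCc1ccoc1[Si](C)(C)C(C)(C)C | intermediate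
12 | C,O-dilithio derivative of 11 (lithium on future C7 and on O13) | [Li]OCc1c([Li])coc1[Si](C)(C)C(C)(C)C | intermediate
13 | tert-butyl 4-[5-(tert-butyldimethylsilyl)-4-(hydroxymethyl)furan-3-yl]-4-oxobutanoate | CC(C)(C)OC(=O)CCC(=O)c1coc([Si](C)(C)C(C)(C)C)c1CO | intermediate
14 | tert-butyl (4S)-4-[5-(tert-butyldimethylsilyl)-4-(hydroxymethyl)furan-3-yl]-4-hydroxybutanoate | CC(C)(C)OC(=O)CC[C@H](O)c1coc([Si](C)(C)C(C)(C)C)c1CO | intermediate
15 | bis-TES ether of 14 (8S) | CC(C)(C)OC(=O)CC[C@H](O[Si](CC)(CC)CC)c1coc([Si](C)(C)C(C)(C)C)c1CO[Si](CC)(CC)CC | intermediate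
16 | lithium enolate of 15 | CC(C)(C)OC(O[Li])=CC[C@H](O[Si](CC)(CC)CC)c1coc([Si](C)(C)C(C)(C)C)c1CO[Si](CC)(CC)CC | intermediate
17 | α-formyl ester (8S; C10 epimers and enol) | CC(C)(C)OC(=O)C(C=O)C[C@H](O[Si](CC)(CC)CC)c1coc([Si](C)(C)C(C)(C)C)c1CO[Si](CC)(CC)CC | intermediate
18 | (Z)-enol tosylate (OTs cis to ester; 8S) | CC(C)(C)OC(=O)/C(=C\OS(=O)(=O)c1ccc(C)cc1)C[C@H](O[Si](CC)(CC)CC)c1coc([Si](C)(C)C(C)(C)C)c1CO[Si](CC)(CC)CC | intermediate
19 | tert-butyl (Z)-enynoate (4S,8S) | CC(C)(C)OC(=O)/C(=C\C#C[C@@](C)(OCc1ccc(OC)cc1)C=C)C[C@H](O[Si](CC)(CC)CC)c1coc([Si](C)(C)C(C)(C)C)c1CO[Si](CC)(CC)CC | intermediate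
20 | (Z)-enynol (4S,8S) | OC/C(=C\C#C[C@@](C)(OCc1ccc(OC)cc1)C=C)C[C@H](O[Si](CC)(CC)CC)c1coc([Si](C)(C)C(C)(C)C)c1CO[Si](CC)(CC)CC | intermediate
21 | alkynyl epoxy alcohol (1R,4S,8S,10S) | CC[Si](CC)(CC)O[C@@H](C[C@@]2(CO)O[C@@H]2C#C[C@@](C)(OCc3ccc(OC)cc3)C=C)c1coc([Si](C)(C)C(C)(C)C)c1CO[Si](CC)(CC)CC | intermediate
22 | O14-TBS ether of 21 | CC[Si](CC)(CC)O[C@@H](C[C@@]2(CO[Si](C)(C)C(C)(C)C)O[C@@H]2C#C[C@@](C)(OCc3ccc(OC)cc3)C=C)c1coc([Si](C)(C)C(C)(C)C)c1CO[Si](CC)(CC)CC | intermediate
23 | butenolide (1R,4S,8S,10S) | CC[Si](CC)(CC)O[C@@H](C[C@@]2(CO[Si](C)(C)C(C)(C)C)O[C@@H]2C#C[C@@](C)(OCc3ccc(OC)cc3)C=C)C1=C(CO[Si](CC)(CC)CC)C(=O)OC1 | intermediate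
24 | vicinal diol from the vinyl group of 23 (carbinol epimers) | CC[Si](CC)(CC)O[C@@H](C[C@@]2(CO[Si](C)(C)C(C)(C)C)O[C@@H]2C#C[C@@](C)(OCc3ccc(OC)cc3)C(O)CO)C1=C(CO[Si](CC)(CC)CC)C(=O)OC1 | intermediate
25 | alkynyl aldehyde (1R,4R,8S,10S) | CC[Si](CC)(CC)O[C@@H](C[C@@]2(CO[Si](C)(C)C(C)(C)C)O[C@@H]2C#C[C@@](C)(OCc3ccc(OC)cc3)C=O)C1=C(CO[Si](CC)(CC)CC)C(=O)OC1 | intermediate
26 | butenolide aldehyde with Z-alkene (1R,2Z,4R,8S,10S) | CC[Si](CC)(CC)O[C@@H](C[C@@]2(CO[Si](C)(C)C(C)(C)C)O[C@@H]2/C=C\[C@@](C)(OCc3ccc(OC)cc3)C=O)C1=C(CO[Si](CC)(CC)CC)C(=O)OC1 | intermediate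
27 | 2-silyloxyfuran aldehyde, key-step precursor (1R,2Z,4R,8S,10S) | CC[Si](CC)(CC)O[C@@H](C[C@@]2(CO[Si](C)(C)C(C)(C)C)O[C@@H]2/C=C\[C@@](C)(OCc3ccc(OC)cc3)C=O)c1coc(O[Si](C)(C)C(C)(C)C)c1CO[Si](CC)(CC)CC | intermediate
28 | ten-membered C5 alcohol, key-step product (1R,2Z,4R,5R,6S,8S,10S) | CC[Si](CC)(CC)O[C@H]1C[C@@]2(CO[Si](C)(C)C(C)(C)C)O[C@@H]2/C=C\[C@@](C)(OCc3ccc(OC)cc3)[C@H](O)[C@H]2OC(=O)C(CO[Si](CC)(CC)CC)=C12 | intermediate
29 | C5 mesylate of 28 | CC[Si](CC)(CC)O[C@H]1C[C@@]2(CO[Si](C)(C)C(C)(C)C)O[C@@H]2/C=C\[C@@](C)(OCc3ccc(OC)cc3)[C@H](OS(C)(=O)=O)[C@H]2OC(=O)C(CO[Si](CC)(CC)CC)=C12 | intermediate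
30 | C4 hydroxy C5 mesylate | CC[Si](CC)(CC)O[C@H]1C[C@@]2(CO[Si](C)(C)C(C)(C)C)O[C@@H]2/C=C\[C@@](C)(O)[C@H](OS(C)(=O)=O)[C@H]2OC(=O)C(CO[Si](CC)(CC)CC)=C12 | intermediate
31 | potassium C4 alkoxide of 30 | CC[Si](CC)(CC)O[C@H]1C[C@@]2(CO[Si](C)(C)C(C)(C)C)O[C@@H]2/C=C\[C@@](C)(O[K])[C@H](OS(C)(=O)=O)[C@H]2OC(=O)C(CO[Si](CC)(CC)CC)=C12 | intermediate
32 | bis-epoxide (1R,2Z,4R,5S,6S,8S,10S) | CC[Si](CC)(CC)O[C@H]1C[C@@]2(CO[Si](C)(C)C(C)(C)C)O[C@@H]2/C=C\[C@@]2(C)O[C@H]2[C@H]2OC(=O)C(CO[Si](CC)(CC)CC)=C12 | intermediate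
33 | 8,13-diol with O14-TBS | O[C@H]1C[C@@]2(CO[Si](C)(C)C(C)(C)C)O[C@@H]2/C=C\[C@@]2(C)O[C@H]2[C@H]2OC(=O)C(CO)=C12 | intermediate
34 | 13-acetate with free O8–H and O14-TBS | O[C@H]1C[C@@]2(CO[Si](C)(C)C(C)(C)C)O[C@@H]2/C=C\[C@@]2(C)O[C@H]2[C@H]2OC(=O)C(COC(C)=O)=C12 | intermediate
35 | (R)-2-methylbutanoic acid | CC[C@@H](C)C(=O)O | starting material
36 | 8-O-[(R)-2-methylbutanoyl] 13-acetate with O14-TBS | CC[C@@H](C)C(=O)O[C@H]1C[C@@]2(CO[Si](C)(C)C(C)(C)C)O[C@@H]2/C=C\[C@@]2(C)O[C@H]2[C@H]2OC(=O)C(COC(C)=O)=C12 | intermediate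
37 | CNP0108300.1 (1R,2Z,4R,5S,6S,8S,10S,2'R) | CC[C@@H](C)C(=O)O[C@H]1C[C@@]2(CO)O[C@@H]2/C=C\[C@@]2(C)O[C@H]2[C@H]2OC(=O)C(COC(C)=O)=C12 | target

Total step count: 27. Longest linear sequence: 23 steps (8 to 37, steps 5–27). Steps 1–3 and step 4 are side branches.

Steps most likely to fail

1. Step 20.
- What may go wrong: ring closure may lose to oligomerisation. Bromide may open the vinyl epoxide during the long addition. The furan may be desilylated without forming a C–C bond, or the C13 silyloxy group may be expelled. Ring strain may override the chelate so that the wrong aldehyde or furan face reacts.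
- Fallback (leaves the route at 18, rejoins at 28): the C5–C6 bond is made between two molecules, which is established chemistry. The ring is then closed at C2=C3 by ring-closing metathesis, which is established for ten-membered carbocycles. Suzuki–Miyaura coupling of 18 with potassium vinyltrifluoroborate (PdCl2(dppf), Cs2CO3) should give the tert-butyl (Z)-dienoate F1. Next, i-Bu2AlH gives the dienol F2 and Sharpless epoxidation with L-(+)-diethyl tartrate gives the vinyl epoxy alcohol F3. TBSCl gives the silyl ether F4, buffered peracetic acid the butenolide F5, and TBSOTf/Et3N the silyloxyfuran F6. The aldehyde partner is made from 1 and 2 as in steps 1 and 2 but with the enantiomeric ligand, by way of the (R)-alcohol F7 and the (R)-aldehyde F8. MgBr2·OEt2 in CH2Cl2 at −78 °C joins F6 and F8 under chelation control to the open-chain aldol F9. The second-generation Grubbs catalyst RuCl2(H2IMes)(PCy3)(=CHPh) in dilute toluene then closes C2=C3 to 28. Any E-isomer would have to be separated.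

2. Step 23.
- What may go wrong: deprotonation at C6 may compete with deprotonation of O4–H and lead to β-elimination of the mesylate. Any excess base may reopen the new epoxide by the same pathway. The ring may also be slow to reach the conformation with O4 anti to the leaving group.
- Fallback (leaves at 28, rejoins at 32): the PMB ether is removed first with DDQ in CH2Cl2/pH 7 buffer to give the 4,5-diol F10. Triflic anhydride and 2,6-lutidine at −78 °C convert the secondary hydroxyl into the C5 triflate F11. On warming, the neutral tertiary hydroxyl displaces it with inversion, so no base stronger than lutidine is ever present.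

3. Step 16.
- What may go wrong: the peracid may attack the unsilylated side of the furan and cleave the ring to an enedione. The acidic medium may strip the primary TES ether, and slow epoxidation of the vinyl group may erode the material.
- Fallback (leaves at 22, rejoins at 23): dye-sensitised photooxygenation (O2, tetraphenylporphyrin, visible light, CH2Cl2, −78 °C) is used, and the silyl group again fixes the carbonyl at C12. This gives the 6-hydroxybutenolide F12. NaBH4 in MeOH followed by mild acidification reduces the masked C6 aldehyde and relactonises to 23.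

Further compounds
F1 | step 20 | tert-butyl (Z)-dienoate (vinyl in place of OTs; 8S) | CC(C)(C)OC(=O)/C(=C\C=C)C[C@H](O[Si](CC)(CC)CC)c1coc([Si](C)(C)C(C)(C)C)c1CO[Si](CC)(CC)CC
F2 | step 20 | (Z)-dienol (8S) | OC/C(=C\C=C)C[C@H](O[Si](CC)(CC)CC)c1coc([Si](C)(C)C(C)(C)C)c1CO[Si](CC)(CC)CC
F3 | step 20 | vinyl epoxy alcohol (1R,8S,10S) | CC[Si](CC)(CC)O[C@@H](C[C@@]2(CO)O[C@@H]2C=C)c1coc([Si](C)(C)C(C)(C)C)c1CO[Si](CC)(CC)CC
F4 | step 20 | O14-TBS ether of F3 | CC[Si](CC)(CC)O[C@@H](C[C@@]2(CO[Si](C)(C)C(C)(C)C)O[C@@H]2C=C)c1coc([Si](C)(C)C(C)(C)C)c1CO[Si](CC)(CC)CC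
F5 | step 20 | vinyl epoxide butenolide (1R,8S,10S) | CC[Si](CC)(CC)O[C@@H](C[C@@]2(CO[Si](C)(C)C(C)(C)C)O[C@@H]2C=C)C1=C(CO[Si](CC)(CC)CC)C(=O)OC1
F6 | step 20 | vinyl epoxide 2-silyloxyfuran (1R,8S,10S) | CC[Si](CC)(CC)O[C@@H](C[C@@]2(CO[Si](C)(C)C(C)(C)C)O[C@@H]2C=C)c1coc(O[Si](C)(C)C(C)(C)C)c1CO[Si](CC)(CC)CC
F7 | step 20 | (R)-2-[(4-methoxybenzyl)oxy]-2-methylbut-3-en-1-ol | C=C[C@@](C)(OCc1ccc(OC)cc1)CO
F8 | step 20 | (R)-2-[(4-methoxybenzyl)oxy]-2-methylbut-3-enal | C=C[C@@](C)(OCc1ccc(OC)cc1)C=O
F9 | step 20 | open-chain aldol with two terminal vinyl groups (1R,4R,5R,6S,8S,10S) | CC[Si](CC)(CC)O[C@@H](C[C@@]2(CO[Si](C)(C)C(C)(C)C)O[C@@H]2C=C)C1=C(CO[Si](CC)(CC)CC)C(=O)O[C@@H]1[C@@H](O)[C@](C)(OCc3ccc(OC)cc3)C=C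
F10 | step 23 | macrocyclic 4,5-diol (1R,2Z,4R,5R,6S,8S,10S) | CC[Si](CC)(CC)O[C@H]1C[C@@]2(CO[Si](C)(C)C(C)(C)C)O[C@@H]2/C=C\[C@@](C)(O)[C@H](O)[C@H]2OC(=O)C(CO[Si](CC)(CC)CC)=C12
F11 | step 23 | C4 hydroxy C5 triflate | CC[Si](CC)(CC)O[C@H]1C[C@@]2(CO[Si](C)(C)C(C)(C)C)O[C@@H]2/C=C\[C@@](C)(O)[C@H](OS(=O)(=O)C(F)(F)F)[C@H]2OC(=O)C(CO[Si](CC)(CC)CC)=C12
F12 | step 16 | 6-hydroxybutenolide (C6 epimers; 1R,4S,8S,10S) | CC[Si](CC)(CC)O[C@@H](C[C@@]2(CO[Si](C)(C)C(C)(C)C)O[C@@H]2C#C[C@@](C)(OCc3ccc(OC)cc3)C=C)C1=C(CO[Si](CC)(CC)CC)C(=O)OC1O
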